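**Retrosynthetic overview**

1. Locants follow the name spiro[2-oxabicyclo[2.2.2]octane-5,2'-oxane]: C1 is the O-bearing bridgehead CH, O2–C3(=O) the lactone bridge, C4 the quaternary bridgehead, C5 (= C2') the spiro carbon, C6 and C7 the CHMe carbons, C8 the ketone; the acetate sits on C4'.
2. Endgame: acetate ⇐ C4' alcohol ⇐ bis-silyl cycloadduct in which the C8 ketone is a silyl enol ether (C7=C8); the C7 hydrogen comes from face-selective protonation.
3. Key disconnection: the carbocycle C1–C6–C5–C4–C8–C7 is opened at C4–C5 and C1–C6 in one retro-[4+2]. This removes both carbon bridges at once and leaves an achiral 4-silyloxy-3,5-dimethyl-2-pyrone (already holding the lactone bridge) and a (Z)-2-ethylidene-oxane (already holding the oxane ring and its four stereocentres).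
4. Enabling feature: C4–C8(=O)–C7–C1 bridged by O2–C3(=O) is a 4-oxygenated 2-pyrone at the enol oxidation level, and the spiro carbon C5 carries the ring oxygen O1', so C5=C6 is an enol ether. The polarities match: nucleophilic C6 bonds to the electrophilic pyrylium α-carbon C1, and oxocarbenium C5 bonds to the ketene-acetal carbon C4.
5. Ring order: oxane ring first (δ-lactone from an all-anti stereotetrad made by two Fráter–Seebach methylations and a chelation-controlled aldol addition, then Takai–Utimoto ethylidenation); pyranone ring second (pyrone from a β-keto ester dianion); carbocycle last.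

Key step: step 11

Remark: the C7 configuration of the target is taken to be the one produced by protonation of the C7=C8 enol from the side of the lactone bridge (kinetic face).

**Route**

Step 1
Reactants: 1 ethyl (R)-3-hydroxybutanoate
Product: 2 ethyl (2R,3R)-3-hydroxy-2-methylbutanoate
Conditions: LiN(i-Pr)2 (2.2 equiv), THF, −78 → −20 °C; MeI, DMPU, −78 → 0 °C; aq. NH4Cl
Reagents that add atoms: iodomethane, CI
Why: Fráter–Seebach alkylation: the lithium-chelated alkoxide–enolate dianion of the β-hydroxy ester should be methylated on the face away from the C3 methyl group, which sets C2 anti to the chiral-pool C3 hydroxyl.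

Step 2
Reactants: 2 ethyl (2R,3R)-3-hydroxy-2-methylbutanoate
Product: 3 ethyl (2R,3R)-3-(benzyloxy)-2-methylbutanoate
Conditions: BnOC(=NH)CCl3, TfOH (cat.), cyclohexane/CH2Cl2, 0 °C → rt
Reagents that add atoms: benzyl 2,2,2-trichloroacetimidate, ClC(Cl)(Cl)C(=N)OCc1ccccc1
Why: Acid-catalysed O-benzylation with the trichloroacetimidate proceeds without base, so the β-hydroxy ester should neither epimerise at C2 nor eliminate, and the benzyl ether becomes the chelating group of step 4.

Step 3
Reactants: 3 ethyl (2R,3R)-3-(benzyloxy)-2-methylbutanoate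
Product: 4 (2R,3R)-3-(benzyloxy)-2-methylbutanal
Conditions: i-Bu2AlH (1.1 equiv), CH2Cl2, −78 °C; aq. KNaC4H4O6 (potassium sodium tartrate)
Reagents that add atoms: none
Why: Partial ester reduction by i-Bu2AlH at −78 °C should stop at the aluminium hemiacetal, which releases the aldehyde only on work-up; the crude aldehyde is used at once so that the α-stereocentre is not exposed to epimerisation.

Step 4
Reactants: 4 (2R,3R)-3-(benzyloxy)-2-methylbutanal; 5 1-(tert-butyldimethylsilyloxy)-1-methoxyethene
Product: 6 methyl (3S,4S,5R)-5-(benzyloxy)-3-hydroxy-4-methylhexanoate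
Conditions: TiCl4 (1.05 equiv), CH2Cl2, −78 °C; then 5, −78 °C; aq. NaHCO3
Reagents that add atoms: none
Why: Chelation-controlled Mukaiyama aldol addition: TiCl4 ties the aldehyde oxygen and the β-benzyloxy oxygen into a six-membered chelate and the silyl ketene acetal should attack the face opposite the α-methyl group (anti-Felkin), which sets the new carbinol C3 anti to the C4 methyl.

Step 5
Reactants: 6 methyl (3S,4S,5R)-5-(benzyloxy)-3-hydroxy-4-methylhexanoate
Product: 7 methyl (2R,3R,4S,5R)-5-(benzyloxy)-3-hydroxy-2,4-dimethylhexanoate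
Conditions: LiN(i-Pr)2 (2.2 equiv), THF, −78 → −20 °C; MeI, DMPU, −78 → −10 °C; aq. NH4Cl
Reagents that add atoms: iodomethane, CI
Why: Second Fráter–Seebach alkylation: methylation of the chelated dianion on the face away from the C3 side chain should set the C2 methyl anti to the C3 hydroxyl and so complete the all-anti stereotetrad.

Step 6
Reactants: 7 methyl (2R,3R,4S,5R)-5-(benzyloxy)-3-hydroxy-2,4-dimethylhexanoate
Product: 9 (3R,4R,5S,6R)-4-hydroxy-3,5,6-trimethyloxan-2-one, via dihydroxy ester 8 (not isolated)
Conditions: H2 (1 atm), Pd/C (10% Pd on carbon), EtOAc, rt; filter; PPTS (cat.), PhMe, 50 °C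
Reagents that add atoms: none
Why: Hydrogenolysis of the benzyl ether over Pd/C frees the C5 hydroxyl, which should lactonise onto the methyl ester under mild acid catalysis (six-membered ring strongly preferred over the β-lactone) without touching a stereocentre.

Step 7
Reactants: 9 (3R,4R,5S,6R)-4-hydroxy-3,5,6-trimethyloxan-2-one
Product: 10 (3R,4R,5R,6R)-4-[(tert-butyldimethylsilyl)oxy]-3,5,6-trimethyloxan-2-one
Conditions: TBSOTf, 2,6-lutidine, CH2Cl2, −78 → 0 °C
Reagents that add atoms: tert-butyldimethylsilyl trifluoromethanesulfonate, CC(C)(C)[Si](C)(C)OS(=O)(=O)C(F)(F)F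
Why: Silylation of the hindered secondary alcohol with the silyl triflate and a hindered base should be clean; the silyl ether masks the oxygen during step 8 and becomes the facial shield of step 11.

Step 8
Reactants: 10 (3R,4R,5R,6R)-4-[(tert-butyldimethylsilyl)oxy]-3,5,6-trimethyloxan-2-one
Product: 11 tert-butyl{[(2Z,3R,4R,5R,6R)-2-ethylidene-3,5,6-trimethyloxan-4-yl]oxy}dimethylsilane
Conditions: CH3CHBr2, TiCl4, Zn, PbCl2 (cat.), TMEDA, THF, 25 °C; Et3N then aq. K2CO3; basic Al2O3
Reagents that add atoms: 1,1-dibromoethane, CC(Br)Br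
Why: Takai–Utimoto alkylidenation: the geminal dimetal ethylidene reagent formed from CH3CHBr2, Zn and TiCl4 converts the lactone carbonyl into the exocyclic enol ether and, as with esters, should give the (Z) isomer (ring oxygen cis to the new methyl), the silyl ether being inert.

Step 9
Reactants: 12 methyl 2-methyl-3-oxopentanoate
Product: 14 4-hydroxy-3,5-dimethyl-2H-pyran-2-one, via formyl keto ester 13 (not isolated)
Conditions: LiN(i-Pr)2 (2.2 equiv), THF, −78 → 0 °C; HCO2Et, −78 → 0 °C; aq. HCl; then DBU (cat.), PhMe, 80 °C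
Reagents that add atoms: ethyl formate, CCOC=O
Why: Huckin–Weiler dianion chemistry: the β-keto ester dianion should be formylated at its γ-carbon by ethyl formate (crossed Claisen condensation) and the hydroxymethylene keto ester 13 should lactonise with loss of methanol to the 4-hydroxy-2-pyrone; no stereocentre is involved.

Step 10
Reactants: 14 4-hydroxy-3,5-dimethyl-2H-pyran-2-one
Product: 15 4-[(tert-butyldimethylsilyl)oxy]-3,5-dimethyl-2H-pyran-2-one
Conditions: TBSCl, imidazole, CH2Cl2, 0 °C → rt; non-aqueous work-up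
Reagents that add atoms: tert-butyl(chloro)dimethylsilane, CC(C)(C)[Si](C)(C)Cl
Why: O-Silylation of the vinylogous acid under standard conditions should give the 4-silyloxy-2-pyrone, the diene partner that carries the C8 oxygen at the enol level.

Step 11
Reactants: 11 tert-butyl{[(2Z,3R,4R,5R,6R)-2-ethylidene-3,5,6-trimethyloxan-4-yl]oxy}dimethylsilane; 15 4-[(tert-butyldimethylsilyl)oxy]-3,5-dimethyl-2H-pyran-2-one
Product: 17 (1R,3'R,4S,4'R,5R,5'R,6S,6'R)-4',8-bis[(tert-butyldimethylsilyl)oxy]-3',4,5',6,6',7-hexamethylspiro[2-oxabicyclo[2.2.2]oct-7-ene-5,2'-oxan]-3-one, via pyrylium triflate 16 (not isolated)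
Conditions: TBSOTf (0.3 equiv), 2,6-di-tert-butyl-4-methylpyridine (0.5 equiv), CH2Cl2, −78 → −30 °C; Et3N, then aq. NaHCO3
Reagents that add atoms: none
Why: Proposed new method: catalytic TBSOTf should silylate the lactone carbonyl oxygen of 15 to give the 2,4-bis(silyloxy)pyrylium ion 16, whose only unsubstituted α-carbon (target C1) is attacked by the nucleophilic β-carbon of enol ether 11 (target C6), after which the tertiary oxocarbenium ion at C5 is captured by the cyclic ketene silyl acetal carbon (target C4) and the silyl group on the new lactone carbonyl passes to the next molecule of 15, so that the net change is a silyl-cation-catalysed, stepwise or highly asynchronous inverse-electron-demand [4+2] cycloaddition. The closest known reaction types are the Lewis-acid-promoted inverse-demand Diels–Alder reaction of 2-pyrones with vinyl ethers to 2-oxabicyclo[2.2.2]octenones, the addition of π-nucleophiles to 4-silyloxypyrylium triflates and the Isler–Mukaiyama addition of oxocarbenium ions to enol ethers. The only ring closed, the carbocycle C1–C6–C5–C4–C8–C7, is formed by intermolecular C1–C6 bonding followed by a 6-(enolexo)-exo-trig attack of C4 on the C5 oxocarbenium carbon, the alternative nucleophilic site C7 being excluded because it would close a four-membered ring. C5 and C6 are controlled by the oxane chair with three equatorial methyl groups, whose axial C4' silyloxy group shields the syn face of the exocyclic double bond so that both bonds form on the opposite face (C4 equatorial and C6 axial on the oxane), and by suprafacial transfer of the (Z) geometry (O1' and the C6 methyl end up cis, both on the side of the lactone bridge). C1 and C4 follow from the orientation of the pyrylium ion over the enol ether, in which the C6 methyl should lie under the unsubstituted ring oxygen and not under the methyl-bearing C7 (avoided syn-pentane contact), and are tied to each other by the bicycle. The step needs regioselectivity (secured by the polarity match and by the single free α-position of 16), face and orientation selectivity (axial silyloxy group; methyl/methyl avoidance) and survival of the acid-labile exocyclic enol ether (hindered pyridine base, low temperature, sub-stoichiometric silyl triflate).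

Step 12
Reactants: 17 (1R,3'R,4S,4'R,5R,5'R,6S,6'R)-4',8-bis[(tert-butyldimethylsilyl)oxy]-3',4,5',6,6',7-hexamethylspiro[2-oxabicyclo[2.2.2]oct-7-ene-5,2'-oxan]-3-one
Product: 18 (1R,3'R,4S,4'R,5S,5'S,6S,6'R,7S)-4'-hydroxy-3',4,5',6,6',7-hexamethylspiro[2-oxabicyclo[2.2.2]octane-5,2'-oxane]-3,8-dione
Conditions: HF·pyridine, pyridine, THF, 0 °C → rt; aq. NaHCO3
Reagents that add atoms: none
Why: Fluoride-assisted cleavage of both silyl groups; the C7=C8 enol set free should be protonated at C7 from the side of the unsubstituted lactone bridge, the other side being screened by the C5–C6 bridge and the oxane ring, which places the C7 methyl as in the target (kinetic protonation of an enol).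

Step 13
Reactants: 18 (1R,3'R,4S,4'R,5S,5'S,6S,6'R,7S)-4'-hydroxy-3',4,5',6,6',7-hexamethylspiro[2-oxabicyclo[2.2.2]octane-5,2'-oxane]-3,8-dione
Product: 19 (1R,3'R,4S,4'R,5S,5'R,6S,6'R,7S)-3',4,5',6,6',7-hexamethyl-3,8-dioxospiro[2-oxabicyclo[2.2.2]octane-5,2'-oxan]-4'-yl acetate
Conditions: Ac2O, pyridine, DMAP (cat.), CH2Cl2, 0 °C → rt
Reagents that add atoms: acetic anhydride, CC(=O)OC(C)=O
Why: DMAP-catalysed acetylation of the secondary alcohol under non-nucleophilic, weakly basic conditions should not open the non-enolisable β-keto lactone (retro-Claisen) nor epimerise C7.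

**Compound list**

1 | ethyl (R)-3-hydroxybutanoate | CCOC(=O)C[C@@H](C)O | starting material
2 | ethyl (2R,3R)-3-hydroxy-2-methylbutanoate | CCOC(=O)[C@H](C)[C@@H](C)O | intermediate
3 | ethyl (2R,3R)-3-(benzyloxy)-2-methylbutanoate | CCOC(=O)[C@H](C)[C@@H](C)OCc1ccccc1 | intermediate
4 | (2R,3R)-3-(benzyloxy)-2-methylbutanal | O=C[C@H](C)[C@@H](C)OCc1ccccc1 | intermediate
5 | 1-(tert-butyldimethylsilyloxy)-1-methoxyethene | COC(=C)O[Si](C)(C)C(C)(C)C | starting material
6 | methyl (3S,4S,5R)-5-(benzyloxy)-3-hydroxy-4-methylhexanoate | COC(=O)C[C@H](O)[C@H](C)[C@@H](C)OCc1ccccc1 | intermediate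
7 | methyl (2R,3R,4S,5R)-5-(benzyloxy)-3-hydroxy-2,4-dimethylhexanoate | COC(=O)[C@H](C)[C@H](O)[C@H](C)[C@@H](C)OCc1ccccc1 | intermediate
8 | methyl (2R,3R,4R,5R)-3,5-dihydroxy-2,4-dimethylhexanoate (dihydroxy ester) | COC(=O)[C@H](C)[C@H](O)[C@H](C)[C@@H](C)O | intermediate (not isolated)
9 | (3R,4R,5S,6R)-4-hydroxy-3,5,6-trimethyloxan-2-one (3-Me, 4-OH and 5-Me cis; 6-Me trans to them) | O[C@@H]1[C@H](C)[C@@H](C)OC(=O)[C@@H]1C | intermediate
10 | (3R,4R,5R,6R)-4-[(tert-butyldimethylsilyl)oxy]-3,5,6-trimethyloxan-2-one | CC(C)(C)[Si](C)(C)O[C@@H]1[C@H](C)[C@@H](C)OC(=O)[C@@H]1C | intermediate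
11 | tert-butyl{[(2Z,3R,4R,5R,6R)-2-ethylidene-3,5,6-trimethyloxan-4-yl]oxy}dimethylsilane (ring oxygen cis to the vinylic methyl) | CC(C)(C)[Si](C)(C)O[C@@H]1[C@H](C)[C@@H](C)O/C(=C\C)[C@@H]1C | intermediate
12 | methyl 2-methyl-3-oxopentanoate (racemic) | CCC(=O)C(C)C(=O)OC | starting material
13 | methyl 2,4-dimethyl-3,5-dioxopentanoate (formyl keto ester, present as its hydroxymethylene enol) | COC(=O)C(C)C(=O)C(C)C=O | intermediate (not isolated)
14 | 4-hydroxy-3,5-dimethyl-2H-pyran-2-one | CC1=COC(=O)C(C)=C1O | intermediate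
15 | 4-[(tert-butyldimethylsilyl)oxy]-3,5-dimethyl-2H-pyran-2-one | CC1=COC(=O)C(C)=C1O[Si](C)(C)C(C)(C)C | intermediate
16 | 2,4-bis[(tert-butyldimethylsilyl)oxy]-3,5-dimethylpyrylium trifluoromethanesulfonate | Cc1c[o+]c(O[Si](C)(C)C(C)(C)C)c(C)c1O[Si](C)(C)C(C)(C)C.[O-]S(=O)(=O)C(F)(F)F | intermediate (not isolated)
17 | (1R,3'R,4S,4'R,5R,5'R,6S,6'R)-4',8-bis[(tert-butyldimethylsilyl)oxy]-3',4,5',6,6',7-hexamethylspiro[2-oxabicyclo[2.2.2]oct-7-ene-5,2'-oxan]-3-one (O1' and C6-Me on the side of the lactone bridge) | CC(C)(C)[Si](C)(C)O[C@@H]1[C@H](C)[C@@H](C)O[C@@]2([C@@H]1C)[C@@H](C)[C@H]1OC(=O)[C@]2(C)C(O[Si](C)(C)C(C)(C)C)=C1C | intermediate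
18 | (1R,3'R,4S,4'R,5S,5'S,6S,6'R,7S)-4'-hydroxy-3',4,5',6,6',7-hexamethylspiro[2-oxabicyclo[2.2.2]octane-5,2'-oxane]-3,8-dione | O[C@@H]1[C@H](C)[C@@H](C)O[C@@]2([C@@H]1C)[C@@H](C)[C@H]1OC(=O)[C@]2(C)C(=O)[C@H]1C | intermediate
19 | (1R,3'R,4S,4'R,5S,5'R,6S,6'R,7S)-3',4,5',6,6',7-hexamethyl-3,8-dioxospiro[2-oxabicyclo[2.2.2]octane-5,2'-oxan]-4'-yl acetate | CC(=O)O[C@@H]1[C@H](C)[C@@H](C)O[C@@]2([C@@H]1C)[C@@H](C)[C@H]1OC(=O)[C@]2(C)C(=O)[C@H]1C | target

**Step count and risks**

Total step count: 13. Longest linear sequence: 11 steps (steps 1–8, then 11–13); the pyrone branch (steps 9–10) is 2 steps.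

Steps most likely to fail:

1. Step 11 (proposed new method). What may go wrong: loss of a proton from the C5 oxocarbenium intermediate before ring closure, acid-induced migration of the exocyclic double bond into the oxane ring, or closure with the pyrylium ion turned the other way round. Fallback (known chemistry; the two C–C bonds are made in two separate operations and the second under reversible conditions): it sets out from 11 and 15 and comes back to the route at 17. Pyrylium salt 16 is made from 15 with one equivalent of TBSOTf (CH2Cl2, −78 °C) and enol ether 11 is added (Isler–Mukaiyama-type addition of a stabilised cation to an enol ether). The C5 cation is then intercepted with MeOH/2,6-lutidine at −78 °C; the same quench methanolyses the silyl groups of the pyranone part and gives the methyl ketal of the open adduct, 6-{1-[4-(tert-butyldimethylsilyloxy)-2-methoxy-3,5,6-trimethyloxan-2-yl]ethyl}-4-hydroxy-3,5-dimethyl-5,6-dihydro-2H-pyran-2-one F1. BF3·OEt2 (CH2Cl2, −40 → 0 °C) then ionises the ketal, and the β-keto lactone enol should close onto the oxocarbenium carbon (Lewis-acid-mediated C-alkylation of a 1,3-dicarbonyl enol by a ketal) to give the C4' silyl ether of 18, 4'-[(tert-butyldimethylsilyl)oxy]-3',4,5',6,6',7-hexamethylspiro[2-oxabicyclo[2.2.2]octane-5,2'-oxane]-3,8-dione F2. Enol silylation of F2 (TBSOTf, Et3N, CH2Cl2, 0 °C; only C7 can enolise) returns 17. The C7 configuration of F1 and F2 is immaterial, because it is erased in 17 and set in step 12.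

2. Step 8. What may go wrong: incomplete alkylidenation of the hindered, α-branched lactone carbonyl with ring opening by the Lewis-acidic titanium species, erosion of the Z/E ratio, or migration of the double bond into the ring during isolation. Fallback (the enol ether is made by ring closure onto an alkyne instead of by carbonyl olefination): it sets out from 10 and comes back to the route at 11. Reduction with i-Bu2AlH (CH2Cl2, −78 °C) gives (3R,4R,5R,6R)-4-[(tert-butyldimethylsilyl)oxy]-3,5,6-trimethyloxan-2-ol F3 (anomeric mixture). Ohira–Bestmann homologation (dimethyl (1-diazo-2-oxopropyl)phosphonate, K2CO3, MeOH, 0 °C) gives (2R,3R,4S,5S)-4-[(tert-butyldimethylsilyl)oxy]-3,5-dimethylhept-6-yn-2-ol F4. Its dilithio derivative (n-BuLi, 2 equiv, THF, −78 °C) is C-methylated with MeI to (2R,3R,4S,5S)-4-[(tert-butyldimethylsilyl)oxy]-3,5-dimethyloct-6-yn-2-ol F5. A 6-exo-dig cycloisomerisation (AuCl (cat.), K2CO3, MeCN, rt) through anti-oxyauration and protodeauration places the vinylic hydrogen trans to oxygen and should therefore give the (Z)-enol ether 11.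

3. Step 12. What may go wrong: poor facial selectivity in the protonation of the C7=C8 enol (a small proton donor may not discriminate between the two sides), or epimerisation at C7 afterwards. Fallback (the C7 hydrogen is delivered by a catalyst surface to an alkene instead of by a proton to an enol): it sets out from 17 and comes back to the route at 18. Saegusa–Ito oxidation (Pd(OAc)2, MeCN, rt; β-hydride elimination can only use a methyl hydrogen because C1 is a bridgehead) gives 4'-[(tert-butyldimethylsilyl)oxy]-3',4,5',6,6'-pentamethyl-7-methylidenespiro[2-oxabicyclo[2.2.2]octane-5,2'-oxane]-3,8-dione F6. HF·pyridine (THF, rt) gives 4'-hydroxy-3',4,5',6,6'-pentamethyl-7-methylidenespiro[2-oxabicyclo[2.2.2]octane-5,2'-oxane]-3,8-dione F7. Hydrogenation (H2, Pd/C, EtOAc, rt) should add hydrogen to the exocyclic alkene from the open side of the lactone bridge and give 18.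

**Further compounds**

F1 | step 11 | 6-{1-[4-(tert-butyldimethylsilyloxy)-2-methoxy-3,5,6-trimethyloxan-2-yl]ethyl}-4-hydroxy-3,5-dimethyl-5,6-dihydro-2H-pyran-2-one (methyl ketal of the open adduct) | CC(C)(C)[Si](C)(C)O[C@@H]1[C@H](C)[C@@H](C)O[C@@](OC)([C@@H]1C)[C@@H](C)[C@H]1OC(=O)C(C)=C(O)[C@H]1C
F2 | step 11 | 4'-[(tert-butyldimethylsilyl)oxy]-3',4,5',6,6',7-hexamethylspiro[2-oxabicyclo[2.2.2]octane-5,2'-oxane]-3,8-dione (C4' silyl ether of 18) | CC(C)(C)[Si](C)(C)O[C@@H]1[C@H](C)[C@@H](C)O[C@@]2([C@@H]1C)[C@@H](C)[C@H]1OC(=O)[C@]2(C)C(=O)[C@H]1C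
F3 | step 8 | (3R,4R,5R,6R)-4-[(tert-butyldimethylsilyl)oxy]-3,5,6-trimethyloxan-2-ol (anomeric mixture) | CC(C)(C)[Si](C)(C)O[C@@H]1[C@H](C)[C@@H](C)OC(O)[C@@H]1C
F4 | step 8 | (2R,3R,4S,5S)-4-[(tert-butyldimethylsilyl)oxy]-3,5-dimethylhept-6-yn-2-ol | C#C[C@H](C)[C@H](O[Si](C)(C)C(C)(C)C)[C@H](C)[C@@H](C)O
F5 | step 8 | (2R,3R,4S,5S)-4-[(tert-butyldimethylsilyl)oxy]-3,5-dimethyloct-6-yn-2-ol | CC#C[C@H](C)[C@H](O[Si](C)(C)C(C)(C)C)[C@H](C)[C@@H](C)O
F6 | step 12 | 4'-[(tert-butyldimethylsilyl)oxy]-3',4,5',6,6'-pentamethyl-7-methylidenespiro[2-oxabicyclo[2.2.2]octane-5,2'-oxane]-3,8-dione | CC(C)(C)[Si](C)(C)O[C@@H]1[C@H](C)[C@@H](C)O[C@@]2([C@@H]1C)[C@@H](C)[C@H]1OC(=O)[C@]2(C)C(=O)C1=C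
F7 | step 12 | 4'-hydroxy-3',4,5',6,6'-pentamethyl-7-methylidenespiro[2-oxabicyclo[2.2.2]octane-5,2'-oxane]-3,8-dione | O[C@@H]1[C@H](C)[C@@H](C)O[C@@]2([C@@H]1C)[C@@H](C)[C@H]1OC(=O)[C@]2(C)C(=O)C1=C
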